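# Hopeafuran by two-carbon ring expansion of an indanone with an aryne

## Analysis of the target

- Hopeafuran (27, C28H18O7) is a resveratrol dimer. A 2-arylbenzofuran (ring A = benzo ring C3a–C7a, ring B = furan O1–C2–C3) and a resorcinol ring (ring D) are clamped together by a seven-membered carbocycle (ring C).
- Ring C consists of C3, C3a and C4 of the benzofuran, a ketone carbon bound to C4, a methine carbon, and two neighbouring carbons of ring D. Six of its seven members are sp2, and each is a ring-fusion atom or carries a substituent.
- 4-Hydroxyphenyl groups sit on C2 (ring E) and on the methine (ring F). Further hydroxyl groups stand on C6 of ring A and on two meta-related carbons of ring D.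
- The methine is the only stereocentre. With the ranking ketone carbon > ring D > ring F > H it is S, and its absolute configuration must come from a reagent or a catalyst because nothing in the molecule can relay it.
- This centre is alpha to an aryl ketone and doubly benzylic, so base or strong acid can erase it through the enol. The five free phenols make the molecule sensitive to oxidants and to cationic chemistry.
- The difficulty lies in closing the crowded ring C with the right oxygenation pattern on rings A and D, and in creating the labile centre late and keeping it.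
- The strategy rests on how ring D joins ring C. The ring D carbon bound to C3 has a CH neighbour, whereas the ring D carbon bound to the methine is flanked by an oxygen-bearing carbon. This contiguous pattern results when a carbon nucleophile adds to the remote carbon of a 3-alkoxyaryne and an acyl group lands on the near one.
- Rings A and D are both 3,5-dioxygenated aryl units, so both halves can be drawn from symmetric building blocks.

## Retrosynthetic reasoning

**Protecting groups and ketone (27 ⇒ 26 ⇒ 25).** 27 is traced back to its pentasilyl ether 26. Aryl silyl ethers fall off under mildly acidic fluoride conditions that do not enolise the ketone, whereas methyl ethers would need a strong Lewis acid in the presence of the stereocentre. 26 is taken back to the secondary alcohol 25, so the ketone appears only two steps before the end and through a non-basic oxidation.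

**Methine C–H and carbinol C–O (25 ⇒ 23, through 24).** Both bonds are cut together, which leads to the flat alkene 23. Chirality is best introduced here because the two alkene carbons differ clearly (CH against C-aryl). Syn addition of hydrogen and boron from a chiral borane fixes the methine in the same event. The forward reaction must put boron on the CH carbon and choose one face. It also completes a 1,2-carbonyl transposition, moving the oxygen that the key step leaves on the ring D side to the C4 side.

**O1–C2 of the furan (23 ⇒ 22 ⇒ 20, through 21).** After a change of protecting groups, ring B is opened to the aryl ketone 20, whose ring A carries a methoxy group next to the carbon that holds the acyl-bearing CH. Only this oxygen can reach the ketone in a five-membered closure, so regiochemistry is not in question. One Lewis-acid operation can strip all six methyl ethers and close the furan by cyclodehydration. It is done before the stereocentre exists.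

**C2–ring E (20 ⇒ 18 + 19, 18 ⇒ 17).** The acyl–aryl bond is cut to the N-methoxy-N-methylamide 18 and the aryl Grignard reagent 19, and 18 comes from ester 17. The ester carbon that the key step carries along thus becomes C2. The forward reaction must stop at the ketone stage.

**Methine–ring F (17 ⇒ 15 + 16, 15 ⇒ 13, through 14).** The aryl–alkene bond is cut to the enol triflate 15 and the boronic acid 16, and 15 is the O-sulfonylated enolate of ketone 13. The ketone has only one enolisable side and the ring fixes the alkene geometry. The ketone is also removed before the ester is touched.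

**C3–ring D and ring D–carbonyl (13 ⇒ 10 + 5, through 11 and 12).** Both bonds from ring D to ring C are cut at once. What remains is the five-membered keto ester 10 and the aryne 11, stored as the silyl triflate 5. The cut is made here because it replaces an end-to-end seven-membered closure by an intermolecular addition followed by ring expansion. The flanking methoxy group of 11 dictates the orientation. The forward reaction has to insert the aryne into the bond between the ester-bearing carbon and the ketone carbon of 10.

**Ring A–ester-bearing carbon (10 ⇒ 9 ⇒ 8 ⇒ 6).** The five-membered ring is opened at this bond to the diazo keto ester 9. This compound comes from the keto ester 8 and then from the acid 6 by two-carbon homologation. Both ortho positions of 6 are equivalent and doubly activated, so the metal-carbenoid ring closure can give only one indanone.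

**Aryne precursor (5 ⇒ 3 ⇒ 2 ⇒ 1, through 4).** The C–Si bond is traced to an oxygen-to-carbon silyl shift in the metalated silyl ether 3. Its bromine is placed next to the hydroxyl group of the symmetric phenol 1.

## Alternatives that were turned down

**Alternative 1:**
- *Disconnection.* Rings B and C are cut together at C3a–C3 and O1–C2. This leads to the (Z)-triarylethylene iodophenol A1, with iodine on the future C3a, a free hydroxyl on the future C7a and an arylalkyne on ring D.
- *Forward key step.* Zerovalent palladium would insert into the C–I bond, and the aryl–palladium bond would add syn to the tethered alkyne in a 7-exo-dig mode. The phenoxide would then close O1–C2 by reductive elimination (an intramolecular Larock heteroannulation), giving the pentabenzyl alkene A2.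
- *For.* Two rings form in one step. A2 is the benzyl counterpart of 23, so the ester-to-ketone work, the Lewis-acid demethylation and the protecting-group change are not needed. Benzyl ethers also allow a neutral last step. On ring economy and protecting-group economy this plan is stronger.
- *Against.* The difficulty moves into A1. It needs a geometrically pure triaryl alkene with ring A cis to ring D. Iodine must sit in the most crowded of three similarly activated positions of ring A. The aryl iodide and the alkyne must also survive, or be introduced among, several palladium-catalysed couplings. The carbopalladation must bend a tether with four ortho substituents into a syn transition state, and reduction or intermolecular pathways compete. The stereocentre still needs the same alkene functionalisation.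
- *Comparison.* The chosen route offers symmetric building blocks, an alkene geometry imposed by the ring, and a ring closure that avoids a direct medium-ring cyclisation.

**Alternative 2:**
- *Disconnection.* Ring D is built from acyclic carbon. Cutting C3–ring D and one bond inside ring D leads to the benzofuran A3, which carries a beta-keto ester chain on C4 and a butynone on C3.
- *Forward key step.* Base would add the keto ester carbon to the alkynone (7-exo-dig Michael addition, closing ring C). The methyl ketone enolate would then attack the ester in a Claisen closure that aromatises, giving the tetracyclic ketone A4 with a free resorcinol ring.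
- *For.* Two C–C bonds and two rings form in one operation. The furan and ring E are already in place, and the ketone lands on the same carbon as in 13, so the later arylation and transposition could be shared. In bonds per step it is as strong as the chosen plan.
- *Against.* A3 is a 2,3,4-trisubstituted benzofuran with two base-sensitive chains, and it needs a long linear preparation. It has three competing acidic sites, among them the benzylic methylene between C4 and the ketone. Oxa-Michael closure through the enol oxygen competes. The Claisen step can occur only from the enone isomer that holds acetyl and ester cis. The new resorcinol must then be protected, which costs a further step.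
- *Comparison.* The chosen route obtains the same ring fusion from a phenol-derived aryne in one step from two short, convergent arms.

**Alternative 3:**
- *Disconnection.* The ketone–methine bond is cut. This leads to the C4 aldehyde A5, whose ring D carries a para-quinone methide.
- *Forward key step.* A chiral carbene catalyst would turn the aldehyde into an acyl anion equivalent that adds 1,6 to the quinone methide carbon (7-exo-trig). This would close ring C and set the stereocentre, giving tetrabenzyl hopeafuran A6.
- *For.* It is the only plan that creates ring, stereocentre and the correct oxidation state in one catalytic step. No carbonyl transposition is needed, and the target is one hydrogenolysis away. On stereochemical economy and on steps after the key step it is clearly stronger.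
- *Against.* A quinone methide without flanking alkyl groups is fleeting and would have to be generated in the flask, whereas the known additions of this kind rely on stabilised di-tert-butyl examples. A seven-membered variant with an aldehyde wedged against the C3 aryl group has no close model. The base that frees the carbene acts on a product whose new centre is enolisable, so the selectivity could be lost as it forms. A5 also needs a fully substituted benzofuran.
- *Comparison.* The chosen route pays with more steps after the key step. In return its ring-forming step is a known reaction type, and its stereo-defining step runs without base.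

Key step: step 7

Assumption: the sense of induction in step 14 is extrapolated from 1-arylcycloalkenes. If the opposite face were attacked, the reagent made from (−)-α-pinene would be used instead. Compounds 10, 12–15, 17, 18, 20 and 21 are racemic at the carbon that later becomes planar C3.

## Route

Step 1
Reactants: 1 3,5-dimethoxyphenol
Product: 2 2-bromo-3,5-dimethoxyphenol
Conditions: NBS (1.0 equiv), CH2Cl2, −78 °C → rt
Reagents that add atoms: N-bromosuccinimide, O=C1CCC(=O)N1Br
Why: Electrophilic aromatic bromination; the position between OH and OMe is activated by all three oxygen substituents and is less crowded than the one between the two methoxy groups, and hydrogen bonding of the phenol to the reagent favours ortho delivery. One equivalent at low temperature limits dibromination.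

Step 2
Reactants: 2 2-bromo-3,5-dimethoxyphenol
Product: 3 (2-bromo-3,5-dimethoxyphenoxy)trimethylsilane
Conditions: HMDS, THF, 70 °C; evaporate
Reagents that add atoms: hexamethyldisilazane, C[Si](C)(C)N[Si](C)(C)C
Why: O-silylation of a phenol with HMDS needs no added base and leaves only a volatile by-product, so 3 can be used after evaporation.

Step 3
Reactants: 3 (2-bromo-3,5-dimethoxyphenoxy)trimethylsilane
Product: 5 3,5-dimethoxy-2-(trimethylsilyl)phenyl trifluoromethanesulfonate, via lithium silylphenoxide 4 (not isolated)
Conditions: n-BuLi, THF, −100 → −78 °C; Tf2O, −78 °C → rt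
Reagents that add atoms: n-butyllithium, [Li]CCCC (lithium of 4 only); trifluoromethanesulfonic anhydride, O=S(=O)(OS(=O)(=O)C(F)(F)F)C(F)(F)F
Why: Bromine–lithium exchange is followed by a 1,3 oxygen-to-carbon silyl shift (retro-Brook rearrangement) driven by formation of the phenoxide 4. O-triflation then gives the usual ortho-silylaryl triflate form of an aryne.

Step 4
Reactants: 6 3,5-dimethoxyphenylacetic acid
Product: 8 methyl 4-(3,5-dimethoxyphenyl)-3-oxobutanoate, via acyl imidazolide 7 (not isolated)
Conditions: CDI, THF, rt; MeO2CCH2CO2K, MgCl2, Et3N, MeCN, rt; 1 M HCl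
Reagents that add atoms: 1,1'-carbonyldiimidazole, O=C(n1ccnc1)n1ccnc1 (imidazolyl group of 7 only); potassium monomethyl malonate, COC(=O)CC(=O)[O-].[K+]
Why: Masamune–Brooks homologation; the magnesium enolate of the malonate half ester is C-acylated by 7 and loses CO2 on acidification. The conditions leave the aryl ethers untouched.

Step 5
Reactants: 8 methyl 4-(3,5-dimethoxyphenyl)-3-oxobutanoate
Product: 9 methyl 2-diazo-4-(3,5-dimethoxyphenyl)-3-oxobutanoate
Conditions: p-ABSA, Et3N, MeCN, 0 °C → rt
Reagents that add atoms: 4-acetamidobenzenesulfonyl azide, CC(=O)Nc1ccc(cc1)S(=O)(=O)N=[N+]=[N-]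
Why: Regitz diazo transfer to an active methylene group flanked by ketone and ester; the benzylic methylene is far less acidic and does not compete.

Step 6
Reactants: 9 methyl 2-diazo-4-(3,5-dimethoxyphenyl)-3-oxobutanoate
Product: 10 methyl 5,7-dimethoxy-2-oxo-2,3-dihydro-1H-indene-1-carboxylate (racemic, largely enolic)
Conditions: Rh2(OAc)4 (1 mol %), CH2Cl2, rt → 40 °C
Reagents that add atoms: none
Why: Formal aromatic C–H insertion of a dirhodium carbenoid (electrophilic aromatic substitution closing a five-membered ring), known for diazo keto esters made from arylacetic acids. The two ortho positions are equivalent and each is activated by an ortho and a para methoxy group, so one indanone results.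

Step 7
Reactants: 10 methyl 5,7-dimethoxy-2-oxo-2,3-dihydro-1H-indene-1-carboxylate; 5 3,5-dimethoxy-2-(trimethylsilyl)phenyl trifluoromethanesulfonate
Product: 13 methyl 1,3,6,8-tetramethoxy-11-oxo-10,11-dihydro-5H-dibenzo[a,d][7]annulene-5-carboxylate (racemic), via 3,5-dimethoxybenzyne 11 (not isolated), via caesium benzocyclobutenoxide 12 (not isolated)
Conditions: 5 (1.25 equiv), CsF (2.5 equiv), MeCN, 80 °C
Reagents that add atoms: caesium fluoride, [F-].[Cs+] (counter-ion of 12 only)
Why: Fluoride attacks the silicon of 5 and triflate leaves, which releases aryne 11 slowly while the same base turns the largely enolic 10 into its enolate. The enolate carbon C1 adds to the aryne carbon remote from the flanking methoxy group, because the inductively withdrawing oxygen distorts the aryne and stabilises the aryl anion that develops next to it; this secures the ring D pattern of the target. The aryl anion then closes onto the neighbouring ring ketone, which is more electrophilic than the ester, in a 4-exo-trig mode to give 12. Strain release and the formation of an ester-stabilised, doubly benzylic carbanion drive cleavage of the old C1–C2 bond, so ring C is not closed end to end but arises by two-carbon expansion of the five-membered ring; protonation gives 13. The closest known reaction type is the fluoride-induced acyl-alkylation of arynes with cyclic beta-keto esters, 2-indanone-1-carboxylates included. No lasting stereocentre is formed, since C5 of 13 is racemic and later becomes planar C3. Besides regiochemistry the step needs C- over O-arylation, which the soft delocalised enolate favours, and single arylation, which the small excess of 5 and the lower acidity of 13 support.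

Step 8
Reactants: 13 methyl 1,3,6,8-tetramethoxy-11-oxo-10,11-dihydro-5H-dibenzo[a,d][7]annulene-5-carboxylate
Product: 15 methyl 1,3,6,8-tetramethoxy-11-(trifluoromethylsulfonyloxy)-5H-dibenzo[a,d][7]annulene-5-carboxylate, via potassium enolate 14 (not isolated)
Conditions: KHMDS (1.05 equiv), THF, −78 °C; PhNTf2, −78 → 0 °C
Reagents that add atoms: potassium hexamethyldisilazide, C[Si](C)(C)[N-][Si](C)(C)C.[K+] (potassium of 14 only); N-phenylbis(trifluoromethanesulfonimide), O=S(=O)(N(c1ccccc1)S(=O)(=O)C(F)(F)F)C(F)(F)F
Why: Enol triflate formation; the benzylic CH2 next to the aryl ketone is the most acidic site, more so than C5–H, whose enolate would have to flatten the tub-shaped ring. The ketone has one enolisable side and the ring fixes the alkene geometry.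

Step 9
Reactants: 15 methyl 1,3,6,8-tetramethoxy-11-(trifluoromethylsulfonyloxy)-5H-dibenzo[a,d][7]annulene-5-carboxylate; 16 4-methoxyphenylboronic acid
Product: 17 methyl 1,3,6,8-tetramethoxy-11-(4-methoxyphenyl)-5H-dibenzo[a,d][7]annulene-5-carboxylate
Conditions: Pd(OAc)2 (5 mol %), SPhos (10 mol %), K3PO4, PhMe/H2O, 80 °C
Reagents that add atoms: none
Why: Suzuki–Miyaura coupling of an enol triflate; a bulky electron-rich phosphine helps zerovalent palladium to insert next to the ortho-methoxy group and speeds reductive elimination to the triaryl alkene. The hindered ester survives the phosphate base.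

Step 10
Reactants: 17 methyl 1,3,6,8-tetramethoxy-11-(4-methoxyphenyl)-5H-dibenzo[a,d][7]annulene-5-carboxylate
Product: 18 N,1,3,6,8-pentamethoxy-11-(4-methoxyphenyl)-N-methyl-5H-dibenzo[a,d][7]annulene-5-carboxamide
Conditions: MeNHOMe·HCl, AlMe3, CH2Cl2, 0 → 40 °C; dilute HCl
Reagents that add atoms: N,O-dimethylhydroxylamine hydrochloride, CNOC.Cl
Why: Weinreb aminolysis of an ester with an aluminium amide, a Lewis-acidic and only weakly basic reagent that converts hindered and enolisable esters without deprotonating C5–H. The alkene and aryl ethers are inert.

Step 11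
Reactants: 18 N,1,3,6,8-pentamethoxy-11-(4-methoxyphenyl)-N-methyl-5H-dibenzo[a,d][7]annulene-5-carboxamide; 19 4-methoxyphenylmagnesium bromide
Product: 20 (4-methoxyphenyl)[1,3,6,8-tetramethoxy-11-(4-methoxyphenyl)-5H-dibenzo[a,d][7]annulen-5-yl]methanone
Conditions: 19 (3 equiv), THF, 0 °C → rt; aq NH4Cl
Reagents that add atoms: none
Why: Weinreb ketone synthesis; the chelated tetrahedral adduct holds until work-up, so addition stops at the ketone. Deprotonation at C5 is disfavoured because the resulting anion would have to flatten the seven-membered ring and would place eight π electrons in it.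

Step 12
Reactants: 20 (4-methoxyphenyl)[1,3,6,8-tetramethoxy-11-(4-methoxyphenyl)-5H-dibenzo[a,d][7]annulen-5-yl]methanone
Product: 22 pentacyclic alkene pentaphenol (hopeafuran skeleton with CH=C(aryl) in place of C(=O)–CH(aryl), CH on benzofuran C4), via hexaphenol ketone 21 (not isolated)
Conditions: BBr3 (12 equiv), CH2Cl2 (dilute), −78 °C → rt; H2O, 0 °C; under Ar
Reagents that add atoms: none
Why: Lewis-acid cleavage of aryl methyl ethers followed by cyclodehydration of an ortho-hydroxyaryl-substituted aryl ketone, a known one-pot entry to 2,3-diarylbenzofurans. Only the C6 oxygen of ring A can reach the ketone in a five-membered closure, and aromatisation of the furan drives loss of the C5 hydrogen.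

Step 13
Reactants: 22 pentacyclic alkene pentaphenol
Product: 23 penta-O-TBS ether of 22
Conditions: TBSCl (7.5 equiv), imidazole, DMAP (cat.), DMF, rt → 40 °C
Reagents that add atoms: tert-butyldimethylsilyl chloride, CC(C)(C)[Si](C)(C)Cl
Why: Standard silylation of phenols, run on crude 22 to limit air oxidation. The silyl ethers tolerate borane and periodinane and can be removed later without base.

Step 14
Reactants: 23 penta-O-TBS ether of 22
Product: 25 penta-O-TBS trans alcohol (carbinol carbon on C4 R, methine carbon S; OH and ring F on opposite faces), via alkyl(isopinocampheyl)borane 24 (not isolated)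
Conditions: IpcBH2 from (+)-α-pinene (3 equiv), THF, −25 °C → rt; 30% H2O2, 3 M aq NaOAc, 0 °C → rt
Reagents that add atoms: monoisopinocampheylborane from (+)-α-pinene, C[C@H]1[C@H](B)C[C@@H]2C[C@H]1C2(C)C (boron and terpene part of 24 only); hydrogen peroxide, OO
Why: Asymmetric hydroboration of a trisubstituted aryl alkene with monoisopinocampheylborane; boron goes to the CH carbon, as favoured both by sterics and by the cation-stabilising aryl groups on the other carbon, and hydrogen is delivered syn to the carbon that bears ring F, which sets the methine as S on the face chosen by the terpene residue. Oxidation with retention gives the trans alcohol, and acetate-buffered peroxide spares the aryl silyl ethers.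

Step 15
Reactants: 25 penta-O-TBS trans alcohol
Product: 26 penta-O-TBS (S)-hopeafuran
Conditions: Dess–Martin periodinane, CH2Cl2, 0 °C → rt
Reagents that add atoms: none
Why: Dess–Martin oxidation is fast and non-basic; it removes the carbinol stereocentre and leaves the neighbouring enolisable methine untouched.

Step 16
Reactants: 26 penta-O-TBS (S)-hopeafuran
Product: 27 (S)-hopeafuran
Conditions: HF·pyridine, THF/pyridine, 0 °C → rt; pH 7 buffer
Reagents that add atoms: none
Why: Acidic fluoride cleaves aryl silyl ethers without generating basic fluoride or free phenoxide, so the alpha-aryl ketone should not enolise. Neutral work-up and rapid purification protect the stereocentre and the phenols.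

## Compound list

1 | 3,5-dimethoxyphenol | COc1cc(O)cc(OC)c1 | starting material
2 | 2-bromo-3,5-dimethoxyphenol | COc1cc(O)c(Br)c(OC)c1 | intermediate
3 | (2-bromo-3,5-dimethoxyphenoxy)trimethylsilane | COc1cc(O[Si](C)(C)C)c(Br)c(OC)c1 | intermediate
4 | lithium 3,5-dimethoxy-2-(trimethylsilyl)phenoxide | COc1cc([O-])c([Si](C)(C)C)c(OC)c1.[Li+] | intermediate
5 | 3,5-dimethoxy-2-(trimethylsilyl)phenyl trifluoromethanesulfonate | COc1cc(OC)c([Si](C)(C)C)c(OS(=O)(=O)C(F)(F)F)c1 | intermediate
6 | 3,5-dimethoxyphenylacetic acid | COc1cc(OC)cc(CC(=O)O)c1 | starting material
7 | 2-(3,5-dimethoxyphenyl)-1-(imidazol-1-yl)ethanone | COc1cc(OC)cc(CC(=O)n2ccnc2)c1 | intermediate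
8 | methyl 4-(3,5-dimethoxyphenyl)-3-oxobutanoate | COC(=O)CC(=O)Cc1cc(OC)cc(OC)c1 | intermediate
9 | methyl 2-diazo-4-(3,5-dimethoxyphenyl)-3-oxobutanoate | COC(=O)C(=[N+]=[N-])C(=O)Cc1cc(OC)cc(OC)c1 | intermediate
10 | methyl 5,7-dimethoxy-2-oxo-2,3-dihydro-1H-indene-1-carboxylate (racemic) | COC(=O)C1C(=O)Cc2cc(OC)cc(OC)c21 | intermediate
11 | 3,5-dimethoxybenzyne | COC1=CC(OC)=CC#C1 | intermediate
12 | caesium alkoxide of the cis-fused benzocyclobutenol formed by closure of the aryl anion on the indanone carbonyl (racemic) | COC(=O)C12c3cc(OC)cc(OC)c3C1([O-])Cc1cc(OC)cc(OC)c12.[Cs+] | intermediate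
13 | methyl 1,3,6,8-tetramethoxy-11-oxo-10,11-dihydro-5H-dibenzo[a,d][7]annulene-5-carboxylate (racemic) | COC(=O)C1c2cc(OC)cc(OC)c2C(=O)Cc2cc(OC)cc(OC)c21 | intermediate
14 | potassium enolate of 13 (C10=C11) | COC(=O)C1c2cc(OC)cc(OC)c2C([O-])=Cc2cc(OC)cc(OC)c21.[K+] | intermediate
15 | methyl 1,3,6,8-tetramethoxy-11-(trifluoromethylsulfonyloxy)-5H-dibenzo[a,d][7]annulene-5-carboxylate (racemic) | COC(=O)C1c2cc(OC)cc(OC)c2C(OS(=O)(=O)C(F)(F)F)=Cc2cc(OC)cc(OC)c21 | intermediate
16 | 4-methoxyphenylboronic acid | COc1ccc(B(O)O)cc1 | starting material
17 | methyl 1,3,6,8-tetramethoxy-11-(4-methoxyphenyl)-5H-dibenzo[a,d][7]annulene-5-carboxylate (racemic) | COC(=O)C1c2cc(OC)cc(OC)c2C(c2ccc(OC)cc2)=Cc2cc(OC)cc(OC)c21 | intermediate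
18 | N,1,3,6,8-pentamethoxy-11-(4-methoxyphenyl)-N-methyl-5H-dibenzo[a,d][7]annulene-5-carboxamide (racemic) | CON(C)C(=O)C1c2cc(OC)cc(OC)c2C(c2ccc(OC)cc2)=Cc2cc(OC)cc(OC)c21 | intermediate
19 | 4-methoxyphenylmagnesium bromide | COc1ccc([Mg]Br)cc1 | starting material
20 | (4-methoxyphenyl)[1,3,6,8-tetramethoxy-11-(4-methoxyphenyl)-5H-dibenzo[a,d][7]annulen-5-yl]methanone (racemic) | COc1ccc(cc1)C(=O)C1c2cc(OC)cc(OC)c2C(c2ccc(OC)cc2)=Cc2cc(OC)cc(OC)c21 | intermediate
21 | (4-hydroxyphenyl)[1,3,6,8-tetrahydroxy-11-(4-hydroxyphenyl)-5H-dibenzo[a,d][7]annulen-5-yl]methanone (racemic, shown free of boron) | Oc1ccc(cc1)C(=O)C1c2cc(O)cc(O)c2C(c2ccc(O)cc2)=Cc2cc(O)cc(O)c21 | intermediate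
22 | pentacyclic alkene pentaphenol (hopeafuran skeleton with CH=C(4-hydroxyphenyl) in place of C(=O)–CH(aryl)) | C1(c2ccc(O)cc2)=Cc2cc(O)cc3oc(-c4ccc(O)cc4)c(c23)-c2cc(O)cc(O)c21 | intermediate
23 | penta-O-TBS ether of 22 | C1(c2ccc(O[Si](C)(C)C(C)(C)C)cc2)=Cc2cc(O[Si](C)(C)C(C)(C)C)cc3oc(-c4ccc(O[Si](C)(C)C(C)(C)C)cc4)c(c23)-c2cc(O[Si](C)(C)C(C)(C)C)cc(O[Si](C)(C)C(C)(C)C)c21 | intermediate
24 | alkyl(isopinocampheyl)borane from syn addition of H–B to 23 (boron on the carbon bound to C4) | C[C@H]1[C@H](B[C@H]3c4cc(O[Si](C)(C)C(C)(C)C)cc5oc(-c6ccc(O[Si](C)(C)C(C)(C)C)cc6)c(c45)-c4cc(O[Si](C)(C)C(C)(C)C)cc(O[Si](C)(C)C(C)(C)C)c4[C@@H]3c3ccc(O[Si](C)(C)C(C)(C)C)cc3)C[C@@H]2C[C@H]1C2(C)C | intermediate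
25 | penta-O-TBS trans alcohol (carbinol R, methine S) | O[C@H]1c2cc(O[Si](C)(C)C(C)(C)C)cc3oc(-c4ccc(O[Si](C)(C)C(C)(C)C)cc4)c(c23)-c2cc(O[Si](C)(C)C(C)(C)C)cc(O[Si](C)(C)C(C)(C)C)c2[C@@H]1c1ccc(O[Si](C)(C)C(C)(C)C)cc1 | intermediate
26 | penta-O-TBS (S)-hopeafuran | O=C1c2cc(O[Si](C)(C)C(C)(C)C)cc3oc(-c4ccc(O[Si](C)(C)C(C)(C)C)cc4)c(c23)-c2cc(O[Si](C)(C)C(C)(C)C)cc(O[Si](C)(C)C(C)(C)C)c2[C@@H]1c1ccc(O[Si](C)(C)C(C)(C)C)cc1 | intermediate
27 | (S)-hopeafuran | O=C1c2cc(O)cc3oc(-c4ccc(O)cc4)c(c23)-c2cc(O)cc(O)c2[C@@H]1c1ccc(O)cc1 | target

## Step count and least certain steps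

Total steps: 16. Longest linear sequence: 13 (steps 4–6 followed by steps 7–16; the aryne arm, steps 1–3, is equally long).

**Step 7 (key step).**
- *Risk.* The aryl anion may be protonated before it reaches the ketone, so that the sequence stops at plain alpha-arylation. Bond formation at C1 may also be slowed by the neighbouring C7 methoxy group, which would leave the aryne to be consumed by O-arylation, by the product or by the solvent.
- *Fallback.* The same two bonds are made one after the other, starting from 10.
  - Pinhey arylation with 3,5-dimethoxyphenyllead triacetate (pyridine, CHCl3) gives the quaternary keto ester methyl 1-(3,5-dimethoxyphenyl)-5,7-dimethoxy-2-oxoindane-1-carboxylate F1. Material from an interrupted aryne addition has the same constitution and can be pooled with it.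
  - Retro-Claisen opening with LiOH in aqueous THF cleaves the C1–C2 bond, helped by the stabilised diarylacetate carbanion, and gives the half ester 2-{2-[1-(3,5-dimethoxyphenyl)-2-methoxy-2-oxoethyl]-3,5-dimethoxyphenyl}acetic acid F2.
  - Intramolecular Friedel–Crafts acylation (TFAA, CH2Cl2) then attacks one of the two equivalent positions of the 3,5-dimethoxyphenyl ring, ortho to one methoxy group and para to the other. This closes ring C and returns to 13.

**Step 14.**
- *Risk.* Hydroboration may be sluggish at a triaryl alkene flanked by a silyloxy group. Facial selectivity may be poor because both substituents on the prochiral carbon are aryl. Warming to force conversion invites retro-hydroboration, and some loss of aryl silyl groups during oxidation is possible.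
- *Fallback.* Oxygen, not hydrogen, is delivered enantioselectively, starting from 23.
  - Shi epoxidation (fructose-derived ketone or its enantiomer, Oxone, K2CO3 buffer, MeCN/DMM/H2O, 0 °C), a reaction known for triaryl alkenes, gives the penta-O-TBS epoxide F3. Its oxygen lies on the face opposite to the one the methine hydrogen must occupy.
  - Meinwald rearrangement (BF3·OEt2, CH2Cl2, −78 °C) opens the epoxide at the diaryl carbon. The hydrogen on the neighbouring carbon shifts across the face it already occupies, which the ring keeps fixed. The chirality is thereby transferred, and 26 is reached directly, bypassing 25.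

**Step 12.**
- *Risk.* Hydrogen bromide formed in the medium may protonate the electron-rich alkene and start cationic oligomerisation. Demethylation or dehydration may stay incomplete, and the polyphenol may be oxidised by air.
- *Fallback.* The Lewis acid is used before the alkene exists and both aryl groups are introduced together, starting from 13.
  - BBr3 removes the four aryl methyl groups, and the C6 phenol lactonises onto the ester to give the trihydroxy keto lactone F4.
  - Silylation (TBSCl, imidazole, DMF) gives the tris-O-TBS keto lactone F5.
  - Double enolisation and sulfonylation (KHMDS, 2.2 equiv; PhNTf2) give the bis(triflate) F6, which contains a benzofuran-2-yl triflate and the ring C enol triflate.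
  - A double Suzuki–Miyaura coupling with 4-(tert-butyldimethylsilyloxy)phenylboronic acid (Pd(OAc)2, SPhos, K3PO4, PhMe) returns to 23.
  - The hydrolytic lability of the heteroaryl triflate is the weak point of this detour.

**Step 11.**
- *Risk.* The basic Grignard reagent may enolise the amide or strip the N-methoxy group by elimination, and addition may be slow because the carbonyl group is buried between two aryl rings.
- *Fallback.* The ketone is built through the aldehyde oxidation level, starting from 17.
  - LiAlH4 (THF, 0 °C) gives the primary alcohol F7.
  - Dess–Martin oxidation gives the aldehyde F8.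
  - Addition of 19 at −78 °C gives the secondary alcohol F9 as a diastereomer mixture.
  - A second Dess–Martin oxidation returns to 20.

**Step 16.**
- *Risk.* Enolisation during desilylation, work-up or chromatography would erode the enantiomeric purity, because the methine hydrogen is alpha to the ketone and doubly benzylic, and the freed phenols raise the polarity and the contact time on silica.
- *Fallback.* A protecting group removed under neutral conditions is used, starting from 22.
  - Benzylation (BnBr, K2CO3, DMF) gives the pentabenzyl alkene F10.
  - Hydroboration–oxidation as in step 14 gives the pentabenzyl trans alcohol F11.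
  - Dess–Martin oxidation gives pentabenzyl (S)-hopeafuran F12.
  - Hydrogenolysis (H2, Pd/C, EtOAc/THF, 1 atm, stopped at full debenzylation) returns to 27.

## Further compounds

F1 | step 7 | methyl 1-(3,5-dimethoxyphenyl)-5,7-dimethoxy-2-oxoindane-1-carboxylate (racemic) | COC(=O)C1(c2cc(OC)cc(OC)c2)C(=O)Cc2cc(OC)cc(OC)c21
F2 | step 7 | 2-{2-[1-(3,5-dimethoxyphenyl)-2-methoxy-2-oxoethyl]-3,5-dimethoxyphenyl}acetic acid (racemic) | COC(=O)C(c1cc(OC)cc(OC)c1)c1c(CC(=O)O)cc(OC)cc1OC
F3 | step 14 | penta-O-TBS epoxide of 23 (CH carbon R, quaternary carbon S) | O1[C@@H]2c3cc(O[Si](C)(C)C(C)(C)C)cc4oc(-c5ccc(O[Si](C)(C)C(C)(C)C)cc5)c(c34)-c3cc(O[Si](C)(C)C(C)(C)C)cc(O[Si](C)(C)C(C)(C)C)c3[C@]12c1ccc(O[Si](C)(C)C(C)(C)C)cc1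
F4 | step 12 | trihydroxy keto lactone (benzofuran-2(3H)-one fused to ring C, racemic) | O=C1Oc2cc(O)cc3CC(=O)c4c(O)cc(O)cc4C1c23
F5 | step 12 | tris-O-TBS keto lactone (racemic) | O=C1Oc2cc(O[Si](C)(C)C(C)(C)C)cc3CC(=O)c4c(O[Si](C)(C)C(C)(C)C)cc(O[Si](C)(C)C(C)(C)C)cc4C1c23
F6 | step 12 | bis(triflate): benzofuran-2-yl triflate and ring C enol triflate, tris-O-TBS | O=S(=O)(Oc1oc2cc(O[Si](C)(C)C(C)(C)C)cc3C=C(OS(=O)(=O)C(F)(F)F)c4c(O[Si](C)(C)C(C)(C)C)cc(O[Si](C)(C)C(C)(C)C)cc4-c1c23)C(F)(F)F
F7 | step 11 | [1,3,6,8-tetramethoxy-11-(4-methoxyphenyl)-5H-dibenzo[a,d][7]annulen-5-yl]methanol (racemic) | OCC1c2cc(OC)cc(OC)c2C(c2ccc(OC)cc2)=Cc2cc(OC)cc(OC)c21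
F8 | step 11 | 1,3,6,8-tetramethoxy-11-(4-methoxyphenyl)-5H-dibenzo[a,d][7]annulene-5-carbaldehyde (racemic) | O=CC1c2cc(OC)cc(OC)c2C(c2ccc(OC)cc2)=Cc2cc(OC)cc(OC)c21
F9 | step 11 | (4-methoxyphenyl)[1,3,6,8-tetramethoxy-11-(4-methoxyphenyl)-5H-dibenzo[a,d][7]annulen-5-yl]methanol (diastereomer mixture, racemic) | COc1ccc(cc1)C(O)C1c2cc(OC)cc(OC)c2C(c2ccc(OC)cc2)=Cc2cc(OC)cc(OC)c21
F10 | step 16 | pentabenzyl ether of 22 | C1(c2ccc(OCc3ccccc3)cc2)=Cc2cc(OCc3ccccc3)cc3oc(-c4ccc(OCc5ccccc5)cc4)c(c23)-c2cc(OCc3ccccc3)cc(OCc3ccccc3)c21
F11 | step 16 | pentabenzyl trans alcohol (carbinol R, methine S) | O[C@H]1c2cc(OCc3ccccc3)cc3oc(-c4ccc(OCc5ccccc5)cc4)c(c23)-c2cc(OCc3ccccc3)cc(OCc3ccccc3)c2[C@@H]1c1ccc(OCc2ccccc2)cc1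
F12 | step 16 | pentabenzyl (S)-hopeafuran | O=C1c2cc(OCc3ccccc3)cc3oc(-c4ccc(OCc5ccccc5)cc4)c(c23)-c2cc(OCc3ccccc3)cc(OCc3ccccc3)c2[C@@H]1c1ccc(OCc2ccccc2)cc1
A1 | alternative 1 | (Z)-triarylethylene iodophenol carrying the arylalkyne on ring D | Oc1cc(OCc2ccccc2)cc(/C=C(/c2ccc(OCc3ccccc3)cc2)c2c(OCc3ccccc3)cc(OCc3ccccc3)cc2C#Cc2ccc(OCc3ccccc3)cc2)c1I
A2 | alternative 1 | pentabenzyl pentacyclic alkene | C1(c2ccc(OCc3ccccc3)cc2)=Cc2cc(OCc3ccccc3)cc3oc(-c4ccc(OCc5ccccc5)cc4)c(c23)-c2cc(OCc3ccccc3)cc(OCc3ccccc3)c21
A3 | alternative 2 | benzofuran with beta-keto ester chain on C4 and butynone on C3 | COC(=O)CC(=O)Cc1cc(OCc2ccccc2)cc2oc(-c3ccc(OCc4ccccc4)cc3)c(C#CC(C)=O)c12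
A4 | alternative 2 | tetracyclic ketone with free resorcinol ring | O=C1Cc2cc(OCc3ccccc3)cc3oc(-c4ccc(OCc5ccccc5)cc4)c(c23)-c2cc(O)cc(O)c21
A5 | alternative 3 | C4 aldehyde with para-quinone methide on ring D | O=Cc1cc(OCc2ccccc2)cc2oc(-c3ccc(OCc4ccccc4)cc3)c(c12)-c1cc(OCc2ccccc2)cc(OCc2ccccc2)c1C=C1C=CC(=O)C=C1
A6 | alternative 3 | tetrabenzyl hopeafuran with free 4-hydroxyphenyl group on the methine | O=C1c2cc(OCc3ccccc3)cc3oc(-c4ccc(OCc5ccccc5)cc4)c(c23)-c2cc(OCc3ccccc3)cc(OCc3ccccc3)c2[C@@H]1c1ccc(O)cc1
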